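## Analysis of the target

Atoms are numbered along the SMILES string of the target 30 (C1, C2, C3, O4, C5 … C26). Ring A is the cyclohexane C5, C6, C7, C8, C14, C16. It is trans-fused to the δ-lactone ring B (C8, C9, C10, O11, C12, C14). C9 is the spiro centre to the cyclohexanone ring C (C9, C17, C19, C20, C24, C23), which the O21–C22 unit bridges to give the tetrahydrofuran ring D (C20, O21, C22, C23, C24).

There are six stereocentres: C5 (R), C8 (S), C9 (R), C14 (S), C20 (S), C23 (S). C20 and C23 are tied together by the bridge. C9 carries C8 on the face of the O21–C22 bridge and C10 on the face of the axial C24 methyl group. H8 and the C14 hydroxyl are trans-diaxial on ring B, and the C5 side chain is equatorial on ring A.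

The sensitive groups are:
- the β-alkoxy ketone C17/C20–O21, which opens by E1cB as soon as C19 is deprotonated;
- the 2-substituted acrolein;
- the tertiary α-hydroxy lactone, whose hydroxyl is 1,4 to C6.

The difficulty lies in the three contiguous congested carbons C8, C9 and C14 around a spiro quaternary centre, and in the base sensitivity of rings C and D, which rules out enolate chemistry once ring D is closed.

The strategy rests on C5. It bears C2(=C1H2)–C3HO, which is the residue left when a carbon radical adds to the β-carbon of a 2-(sulfonylmethyl)enal and the sulfonyl radical leaves from C1. C5–C6 can therefore be the last bond and ring A the last ring.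

## Retrosynthetic reasoning

**C5–C6 (30 ⇒ 29).** Cutting ring A between C5 and C6 leaves a primary iodide at C6 and a 2-(ethylsulfonylmethyl)enal on C16. The forward radical addition–fragmentation must close ring A, create the exocyclic C1 methylene and set C5 in one event. It was preferred to a cut at C5–C16 because the C7 and C16 arms then sit on the rigid lactone, and the acrolein is not exposed to any earlier step.

**C5=C2 (29 ⇒ 23 + 28).** The trisubstituted alkene is cut by cross-metathesis into the allyl carbinol 23 and the enal 28. This brings in the acceptor in one step, under neutral conditions, after the iodide is in place. 28 comes from 24 and 25 through 26 and 27.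

**C14–C16 (23 ⇒ 19 + 20, through 21 and 22).** The tertiary carbinol is cut to the α-keto lactone 19 and allyl bromide 20. An enolate at C14 is not an option: the C19 protons of the ketone are more acidic, and their enolate expels O21. The target also needs the carbon to arrive last, on the open face of C14, trans to the C7 arm and anti to the axial C9–C17 bond. A neutral Barbier-type addition to the ketone does this and leaves the hydroxyl free. The iodide is made afterwards from the silyl ether (21 ⇒ 22 ⇒ 23).

**C14=O and the lactone C–O bond (19 ⇒ 18 ⇒ 16, through 17).** The C14 ketone is masked as the exocyclic methylene of lactone 18, removed by ozonolysis. Ring B is opened at O11–C12 to the hydroxy ester 17, which comes from reduction of the aldehyde 16. No oxidation-state change at C12 is then needed.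

**C8–C9 (16 ⇒ 15).** The quaternary centre and its neighbour are cut together by a Claisen rearrangement of the allyl enol ether 15. The bicyclic core is kept intact for this step because its syn-axial methyl group directs the new bond to the bridge face of C9, and the chair transition state relays C9 to C8.

**O21–C20 and O–C16 (15 ⇒ 13 ⇒ 8 + 12, through 14).** Ring D is opened by a retro-oxa-Michael cut to the enone 13, and the enol ether is cut to the hydroxymethylene ketone 8 and the bromide 12. The order matters: C10 must be on C9 before ring D closes, while the enone has a single enolisable position. The bromide 12 comes from 9 and 10 by a Morita–Baylis–Hillman reaction (11) and allylic bromination.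

**C9–C10, C22–C23 and the ring (8 ⇒ 7 ⇒ 6 ⇒ 4 ⇒ 2 + 3; 2 ⇒ 1).** C10 is removed by a retro-formylation. C22 is traced through the silyl ether 7, the alcohol 6 and the aldehyde 5 to the styryl group of 4. That group is put on one of the two homotopic enone halves of dienone 2 by an asymmetric rhodium-catalysed 1,4-addition of 3, and 2 comes from 1 by dehydrogenation.

## Alternatives that were turned down

**Alternative 1: oxymethyl radical closure of ring D.**
- Disconnection: C22–C23.
- Forward key step: in selenide A1 a tin hydride generates the O21-bound methyl radical, which adds 5-exo to C23 of the enone. The C9 radical takes a hydrogen atom, giving the bicyclic ketone A2.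
- For it: the radical is nucleophilic and the acceptor electron-poor; the bridge forces the cis relation of C20 and C23; no intermolecular conjugate addition at the neopentyl carbon C23 is needed, and on that point it is stronger than the chosen route.
- Against it: A2 is only the core with C9–H. The quaternary C9 would then have to be built on a ketone whose other α-carbon is β to O21, which is the enolisation problem the chosen route avoids. A1 requires etherification of a β-hydroxy ketone under base, which invites dehydration. Rings A and B and the enal are all left for later.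
- Comparison: the chosen strategy closes ring D by a simple oxa-Michael addition (13 to 15). It fixes C10 on C9 while only one α-position exists, and it keeps the radical step for the end, where it gives the enal, ring A and C5 together.

**Alternative 2: late C–H etherification.**
- Disconnection: O21–C22.
- Forward key step: the C20 alcohol A3 is turned into its hypoiodite by a hypervalent iodine oxidant and iodine under light. The alkoxy radical abstracts hydrogen from the C22 methyl group, and substitution of the resulting iodide closes ring D to give A4.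
- For it: C22 enters as a plain methyl group, for which asymmetric conjugate addition is very well established, and the 1,3-diaxial hydroxyl/methyl geometry suits 1,5-hydrogen transfer. On the directness of ring D it is at least as strong as the chosen route.
- Against it: the alkoxy radical sits next to the quaternary C24, so β-scission to a tertiary radical competes. A3 is a β-hydroxy ketone that dehydrates easily. The oxidative photochemical step runs on a molecule that already carries the acrolein and the allylic C5–H. The C14 silyl ether adds a deprotection after the key step.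
- Comparison: the chosen strategy also uses a radical step, but a reductive, polarity-matched chain in which the acrolein is formed by the step itself and nothing follows.

**Alternative 3: oxocarbenium–enol silane closure of ring C.**
- Disconnection: C19–C20.
- Forward key step: a silyl triflate and an amine base convert the methyl ketone of A5 into its enol silane and the lactol acetate into the C20 oxocarbenium ion. These join to give A6.
- For it: enolisation of a methyl ketone next to a quaternary carbon is unambiguous, and the bridge dictates C20. In regiocontrol of ring C and in convergence it is stronger than the chosen route.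
- Against it: the cationic carbon is neopentyl. The tertiary hydroxyl is silylated under the conditions. The β-alkoxy ketone product can ionise back under the same Lewis acid. C8 and C9 must be set without the bicyclic bias used here. A6 carries an isopropenyl group, so an allylic oxidation that must tell the methyl group from the tertiary allylic C5–H follows the key step.
- Comparison: the chosen strategy ends at 30 itself and uses the closed C/D bicycle as the control element for C9 and C8.

Key step: step 20

Assumption: 3, 9 and 24 are taken as purchasable, and the sense of induction of (S)-BINAP in step 2 is taken by analogy with cyclohex-2-enone (the antipodal ligand serves if it is reversed).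

## Route

Step 1
Reactants: 1 4,4-dimethylcyclohex-2-en-1-one
Product: 2 4,4-dimethylcyclohexa-2,5-dien-1-one
Conditions: DDQ, 1,4-dioxane, reflux
Reagents that add atoms: none
Why: Quinone dehydrogenation of an enone to the cross-conjugated dienone; the quaternary C24 blocks aromatisation.

Step 2
Reactants: 2 4,4-dimethylcyclohexa-2,5-dien-1-one; 3 (E)-2-phenylethenylboronic acid
Product: 4 (5S)-4,4-dimethyl-5-[(E)-2-phenylethenyl]cyclohex-2-en-1-one
Conditions: [Rh(acac)(C2H4)2] (3 mol %), (S)-BINAP, 3 (1.3 equiv), dioxane/H2O 10:1, 100 °C
Reagents that add atoms: none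
Why: Hayashi–Miyaura asymmetric 1,4-addition of an alkenylboronic acid; the two enone halves of 2 are homotopic, so ligand-controlled face selection sets C23, and the small excess of 3 limits a second addition.

Step 3
Reactants: 4 (5S)-4,4-dimethyl-5-[(E)-2-phenylethenyl]cyclohex-2-en-1-one
Product: 6 (5R)-5-(hydroxymethyl)-4,4-dimethylcyclohex-2-en-1-one, via aldehyde 5 (not isolated)
Conditions: O3, CH2Cl2, −78 °C (Sudan Red 7B end point); PPh3; then NaBH(OAc)3, AcOH, 0 °C
Reagents that add atoms: ozone ([O-][O+]=O)
Why: The electron-rich styryl alkene is ozonised much faster than the enone alkene; the α-stereogenic aldehyde is reduced in the same flask by NaBH(OAc)3, which reduces aldehydes and leaves the enone ketone.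

Step 4
Reactants: 6 (5R)-5-(hydroxymethyl)-4,4-dimethylcyclohex-2-en-1-one
Product: 7 (5R)-5-{[tert-butyl(dimethyl)silyl]oxymethyl}-4,4-dimethylcyclohex-2-en-1-one
Conditions: TBSCl, imidazole, CH2Cl2, 0 °C
Reagents that add atoms: tert-butyl(chloro)dimethylsilane (CC(C)(C)[Si](C)(C)Cl)
Why: Silylation of the primary alcohol, done at once on crude 6 so that the alcohol does not add to the enone before C9 is functionalised.

Step 5
Reactants: 7 (5R)-5-{[tert-butyl(dimethyl)silyl]oxymethyl}-4,4-dimethylcyclohex-2-en-1-one
Product: 8 (5S,6Z)-5-{[tert-butyl(dimethyl)silyl]oxymethyl}-6-(hydroxymethylidene)-4,4-dimethylcyclohex-2-en-1-one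
Conditions: NaH, HCO2Et, EtOH (cat.), THF, 0 °C to rt; aq. HCl
Reagents that add atoms: ethyl formate (CCOC=O)
Why: Claisen condensation (formylation) of the enone; C9 is the only enolisable position of 7, so the regiochemistry that would be lost after closure of ring D is fixed here.

Step 6
Reactants: 9 3-[(triisopropylsilyl)oxy]propanal; 10 methyl prop-2-enoate
Product: 11 methyl 3-hydroxy-2-methylidene-5-[(triisopropylsilyl)oxy]pentanoate (racemic)
Conditions: DABCO (0.5 equiv), MeOH, rt
Reagents that add atoms: none
Why: Morita–Baylis–Hillman reaction of an unhindered aliphatic aldehyde with an acrylate.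

Step 7
Reactants: 11 methyl 3-hydroxy-2-methylidene-5-[(triisopropylsilyl)oxy]pentanoate
Product: 12 methyl (2Z)-2-(bromomethyl)-5-[(triisopropylsilyl)oxy]pent-2-enoate
Conditions: NBS, Me2S, CH2Cl2, 0 °C to rt
Reagents that add atoms: N-bromosuccinimide (O=C1CCC(=O)N1Br)
Why: Bromide displaces the alkoxysulfonium ion with allylic transposition (SN2′), which gives the 2-(bromomethyl)enoate with the chain cis to CH2Br, the usual outcome for acrylate-derived adducts.

Step 8
Reactants: 8 (5S,6Z)-5-{[tert-butyl(dimethyl)silyl]oxymethyl}-6-(hydroxymethylidene)-4,4-dimethylcyclohex-2-en-1-one; 12 methyl (2Z)-2-(bromomethyl)-5-[(triisopropylsilyl)oxy]pent-2-enoate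
Product: 13 methyl (2E)-2-({[(E)-{(6S)-6-{[tert-butyl(dimethyl)silyl]oxymethyl}-5,5-dimethyl-2-oxocyclohex-3-en-1-ylidene}methyl]oxy}methyl)-5-[(triisopropylsilyl)oxy]pent-2-enoate
Conditions: Cs2CO3, DMF, 0 °C
Reagents that add atoms: none
Why: O-Alkylation of a vinylogous acid: the cesium salt in DMF should react at the formyl oxygen by direct SN2 displacement at the primary allylic bromide, which keeps the enoate geometry (C7 cis to C16). The enol ether is expected as the more stable E isomer, oxygen anti to the ketone.

Step 9
Reactants: 13 the enol ether of step 8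
Product: 15 methyl (2E)-2-({[(E)-{(1S,5S)-8,8-dimethyl-3-oxo-6-oxabicyclo[3.2.1]octan-2-ylidene}methyl]oxy}methyl)-5-[(triisopropylsilyl)oxy]pent-2-enoate, via primary alcohol 14 (not isolated)
Conditions: Bu4NF (1.1 equiv), THF, 0 °C
Reagents that add atoms: none
Why: Fluoride removes the primary TBS group faster than the primary TIPS group, and the C22 alkoxide adds 5-exo-trig to C20 (intramolecular oxa-Michael addition). This is possible only on the face that carries C22, so C20 is set cis-bridged; attack at the enol ether carbon C10 would be 5-endo.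

Step 10
Reactants: 15 the bicyclic allyl enol ether of step 9
Product: 16 methyl (3S)-3-[(1S,2S,5S)-2-formyl-8,8-dimethyl-3-oxo-6-oxabicyclo[3.2.1]octan-2-yl]-2-methylidene-5-[(triisopropylsilyl)oxy]pentanoate
Conditions: PhMe, 160 °C (sealed tube), BHT (cat.)
Reagents that add atoms: none
Why: Claisen rearrangement of an allyl vinyl ether. The syn-axial C24 methyl group shields one face of C9, so C8 should bond on the face of the O21–C22 bridge. In the chair transition state of the E enol ether only the hydrogen on C8 points under the bridge and the C7 chain is pseudo-axial, which gives the C8/C9 relation of the target; the boat would drive the C7 chain into C22.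

Step 11
Reactants: 16 the keto aldehyde of step 10
Product: 18 8,8-dimethyl-5′-methylidene-4′-{2-[(triisopropylsilyl)oxy]ethyl}spiro[6-oxabicyclo[3.2.1]octane-2,3′-oxane]-3,6′-dione (C8/C9/C20/C23 as in 30), via hydroxy ester 17 (not isolated)
Conditions: NaBH4, MeOH/CH2Cl2, −78 °C; AcOH; then CSA (cat.), PhMe, 80 °C
Reagents that add atoms: none
Why: Borohydride at low temperature reduces the aldehyde and leaves the hindered C17 ketone and the acrylate. Acid-catalysed lactonisation of the C10 alcohol onto the methyl ester closes ring B; acid is used so that neither retro-aldol loss of C10 nor oxa-Michael addition to the acrylate intervenes.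

Step 12
Reactants: 18 the α-methylene lactone of step 11
Product: 19 8,8-dimethyl-4′-{2-[(triisopropylsilyl)oxy]ethyl}spiro[6-oxabicyclo[3.2.1]octane-2,3′-oxane]-3,5′,6′-trione (C8/C9/C20/C23 as in 30)
Conditions: O3, CH2Cl2, −78 °C; Me2S
Reagents that add atoms: ozone ([O-][O+]=O)
Why: Ozonolysis of the only alkene unmasks the C14 ketone.

Step 13
Reactants: 19 the α-keto lactone of step 12; 20 3-bromoprop-1-ene (allyl bromide)
Product: 21 5′-hydroxy-8,8-dimethyl-5′-(prop-2-en-1-yl)-4′-{2-[(triisopropylsilyl)oxy]ethyl}spiro[6-oxabicyclo[3.2.1]octane-2,3′-oxane]-3,6′-dione (C8/C9/C14/C20/C23 as in 30)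
Conditions: In (powder), DMF, rt
Reagents that add atoms: none
Why: Barbier allylation: the allylindium reagent adds to the activated α-keto lactone carbonyl and should ignore the hindered C17 ketone and the lactone, without base, so the β-alkoxy ketone stays closed. Attack anti to the axial C9–C17 bond and trans to the C7 arm (equatorial attack) puts the allyl group equatorial and the hydroxyl axial, as in the target.

Step 14
Reactants: 21 the silyl ether of step 13
Product: 22 5′-hydroxy-4′-(2-hydroxyethyl)-8,8-dimethyl-5′-(prop-2-en-1-yl)spiro[6-oxabicyclo[3.2.1]octane-2,3′-oxane]-3,6′-dione (stereocentres as in 30)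
Conditions: HF·pyridine, pyridine, THF, 0 °C to rt
Reagents that add atoms: none
Why: Acidic fluoride cleaves the TIPS ether and leaves the tertiary alcohol, the lactone and the β-alkoxy ketone.

Step 15
Reactants: 22 the diol of step 14
Product: 23 5′-hydroxy-4′-(2-iodoethyl)-8,8-dimethyl-5′-(prop-2-en-1-yl)spiro[6-oxabicyclo[3.2.1]octane-2,3′-oxane]-3,6′-dione (stereocentres as in 30)
Conditions: I2, PPh3, imidazole, CH2Cl2, 0 °C
Reagents that add atoms: iodine (II)
Why: Appel iodination of the primary alcohol; the tertiary C14 hydroxyl does not react, and low temperature with excess iodide keeps substitution ahead of tetrahydrofuran formation.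

Step 16
Reactants: 24 methyl 2-(bromomethyl)prop-2-enoate; 25 sodium ethanesulfinate
Product: 26 methyl 2-[(ethylsulfonyl)methyl]prop-2-enoate
Conditions: DMF, rt
Reagents that add atoms: none
Why: S-Alkylation of the sulfinate by the allylic bromide (SN2 and SN2′ give the same product).

Step 17
Reactants: 26 methyl 2-[(ethylsulfonyl)methyl]prop-2-enoate
Product: 27 2-[(ethylsulfonyl)methyl]prop-2-en-1-ol
Conditions: i-Bu2AlH (2.2 equiv), CH2Cl2, −78 °C; Rochelle salt
Reagents that add atoms: none
Why: 1,2-Reduction of the acrylate ester to the allylic alcohol by an electrophilic hydride at low temperature.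

Step 18
Reactants: 27 2-[(ethylsulfonyl)methyl]prop-2-en-1-ol
Product: 28 2-[(ethylsulfonyl)methyl]prop-2-enal
Conditions: MnO2, CH2Cl2, rt
Reagents that add atoms: none
Why: Neutral oxidation of an allylic alcohol to the enal; 28 is used fresh.

Step 19
Reactants: 23 the iodide of step 15; 28 2-[(ethylsulfonyl)methyl]prop-2-enal
Product: 29 (2Z)-2-[(ethylsulfonyl)methyl]-4-[5′-hydroxy-4′-(2-iodoethyl)-8,8-dimethyl-3,6′-dioxospiro[6-oxabicyclo[3.2.1]octane-2,3′-oxan]-5′-yl]but-2-enal (stereocentres as in 30)
Conditions: second-generation Hoveyda–Grubbs catalyst [(H2IMes)Cl2Ru=CH(C6H4-2-OiPr)] (10 mol %), 28 (4 equiv), CH2Cl2, 40 °C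
Reagents that add atoms: none
Why: Olefin cross-metathesis of a monosubstituted alkene with an excess of a 2-substituted acrolein that hardly homodimerises; the primary iodide, tertiary alcohol and sulfone are tolerated, and the alkene geometry does not matter for step 20.

Step 20
Reactants: 29 the ring A seco iodide of step 19
Product: 30 the target
Conditions: dilauroyl peroxide (0.3 equiv, portions), ClCH2CH2Cl (0.01 M), reflux
Reagents that add atoms: none
Why: The peroxide starts a chain in which an ethyl radical abstracts iodine from C6; the primary C6 radical adds to C5 of the tethered enal, and the α-formyl radical at C2 breaks the C1–S bond to give the C1 methylene. The ethylsulfonyl radical loses SO2 and returns the ethyl radical. The closest known reaction type is the tin-free radical allylation of iodides with allyl ethyl sulfones by addition and β-fragmentation, used here intramolecularly. Ring A closes 6-exo-trig. C5 is set by a chair transition state on the trans-fused lactone, whose C7 and C16 arms are equatorial and gauche, so the forming side chain goes equatorial, trans to the C8–C9 bond. The step needs cyclisation to outrun 1,5-hydrogen transfer from C16 and intermolecular radical addition to the enal; the match of a nucleophilic radical with an electron-poor alkene, the preorganised arms and high dilution should secure this. Either alkene geometry of 29 leads to the same product.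

## Compound list

1 | 4,4-dimethylcyclohex-2-en-1-one | CC1(C)CCC(=O)C=C1 | starting material
2 | 4,4-dimethylcyclohexa-2,5-dien-1-one | CC1(C)C=CC(=O)C=C1 | intermediate
3 | (E)-2-phenylethenylboronic acid | OB(O)/C=C/c1ccccc1 | starting material
4 | (5S)-4,4-dimethyl-5-[(E)-2-phenylethenyl]cyclohex-2-en-1-one | O=C1C[C@@H](/C=C/c2ccccc2)C(C)(C)C=C1 | intermediate
5 | (1R)-2,2-dimethyl-5-oxocyclohex-3-ene-1-carbaldehyde | O=C[C@@H]1CC(=O)C=CC1(C)C | intermediate
6 | (5R)-5-(hydroxymethyl)-4,4-dimethylcyclohex-2-en-1-one | OC[C@@H]1CC(=O)C=CC1(C)C | intermediate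
7 | (5R)-5-{[tert-butyl(dimethyl)silyl]oxymethyl}-4,4-dimethylcyclohex-2-en-1-one | CC(C)(C)[Si](C)(C)OC[C@@H]1CC(=O)C=CC1(C)C | intermediate
8 | (5S,6Z)-5-{[tert-butyl(dimethyl)silyl]oxymethyl}-6-(hydroxymethylidene)-4,4-dimethylcyclohex-2-en-1-one | CC(C)(C)[Si](C)(C)OC[C@@H]1/C(=C/O)C(=O)C=CC1(C)C | intermediate
9 | 3-[(triisopropylsilyl)oxy]propanal | CC(C)[Si](OCCC=O)(C(C)C)C(C)C | starting material
10 | methyl prop-2-enoate | C=CC(=O)OC | starting material
11 | methyl 3-hydroxy-2-methylidene-5-[(triisopropylsilyl)oxy]pentanoate (racemic) | C=C(C(=O)OC)C(O)CCO[Si](C(C)C)(C(C)C)C(C)C | intermediate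
12 | methyl (2Z)-2-(bromomethyl)-5-[(triisopropylsilyl)oxy]pent-2-enoate | COC(=O)/C(CBr)=C/CCO[Si](C(C)C)(C(C)C)C(C)C | intermediate
13 | methyl (2E)-2-({[(E)-{(6S)-6-{[tert-butyl(dimethyl)silyl]oxymethyl}-5,5-dimethyl-2-oxocyclohex-3-en-1-ylidene}methyl]oxy}methyl)-5-[(triisopropylsilyl)oxy]pent-2-enoate | CC(C)(C)[Si](C)(C)OC[C@@H]1/C(=C\OC/C(C(=O)OC)=C\CCO[Si](C(C)C)(C(C)C)C(C)C)C(=O)C=CC1(C)C | intermediate
14 | methyl (2E)-2-({[(E)-{(6S)-6-(hydroxymethyl)-5,5-dimethyl-2-oxocyclohex-3-en-1-ylidene}methyl]oxy}methyl)-5-[(triisopropylsilyl)oxy]pent-2-enoate | OC[C@@H]1/C(=C\OC/C(C(=O)OC)=C\CCO[Si](C(C)C)(C(C)C)C(C)C)C(=O)C=CC1(C)C | intermediate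
15 | methyl (2E)-2-({[(E)-{(1S,5S)-8,8-dimethyl-3-oxo-6-oxabicyclo[3.2.1]octan-2-ylidene}methyl]oxy}methyl)-5-[(triisopropylsilyl)oxy]pent-2-enoate | O=C1C[C@@H]2OC[C@@H](C2(C)C)/C1=C\OC/C(C(=O)OC)=C\CCO[Si](C(C)C)(C(C)C)C(C)C | intermediate
16 | methyl (3S)-3-[(1S,2S,5S)-2-formyl-8,8-dimethyl-3-oxo-6-oxabicyclo[3.2.1]octan-2-yl]-2-methylidene-5-[(triisopropylsilyl)oxy]pentanoate | C=C(C(=O)OC)[C@@H](CCO[Si](C(C)C)(C(C)C)C(C)C)[C@]1(C=O)C(=O)C[C@@H]2OC[C@H]1C2(C)C | intermediate
17 | methyl (3S)-3-[(1S,2S,5S)-2-(hydroxymethyl)-8,8-dimethyl-3-oxo-6-oxabicyclo[3.2.1]octan-2-yl]-2-methylidene-5-[(triisopropylsilyl)oxy]pentanoate | C=C(C(=O)OC)[C@@H](CCO[Si](C(C)C)(C(C)C)C(C)C)[C@]1(CO)C(=O)C[C@@H]2OC[C@H]1C2(C)C | intermediate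
18 | 8,8-dimethyl-5′-methylidene-4′-{2-[(triisopropylsilyl)oxy]ethyl}spiro[6-oxabicyclo[3.2.1]octane-2,3′-oxane]-3,6′-dione, C8, C9, C20, C23 as in 30 | CC(C)[Si](C(C)C)(C(C)C)OCC[C@H]1[C@]2(COC(=O)C1=C)C(=O)C[C@@H]1OC[C@H]2C1(C)C | intermediate
19 | 8,8-dimethyl-4′-{2-[(triisopropylsilyl)oxy]ethyl}spiro[6-oxabicyclo[3.2.1]octane-2,3′-oxane]-3,5′,6′-trione, C8, C9, C20, C23 as in 30 | CC(C)[Si](C(C)C)(C(C)C)OCC[C@H]1[C@]2(COC(=O)C1=O)C(=O)C[C@@H]1OC[C@H]2C1(C)C | intermediate
20 | 3-bromoprop-1-ene (allyl bromide) | C=CCBr | starting material
21 | 5′-hydroxy-8,8-dimethyl-5′-(prop-2-en-1-yl)-4′-{2-[(triisopropylsilyl)oxy]ethyl}spiro[6-oxabicyclo[3.2.1]octane-2,3′-oxane]-3,6′-dione, stereocentres as in 30 | CC(C)[Si](C(C)C)(C(C)C)OCC[C@H]1[C@]2(COC(=O)[C@]1(O)CC=C)C(=O)C[C@@H]1OC[C@H]2C1(C)C | intermediate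
22 | 5′-hydroxy-4′-(2-hydroxyethyl)-8,8-dimethyl-5′-(prop-2-en-1-yl)spiro[6-oxabicyclo[3.2.1]octane-2,3′-oxane]-3,6′-dione, stereocentres as in 30 | OCC[C@H]1[C@]2(COC(=O)[C@]1(O)CC=C)C(=O)C[C@@H]1OC[C@H]2C1(C)C | intermediate
23 | 5′-hydroxy-4′-(2-iodoethyl)-8,8-dimethyl-5′-(prop-2-en-1-yl)spiro[6-oxabicyclo[3.2.1]octane-2,3′-oxane]-3,6′-dione, stereocentres as in 30 | ICC[C@H]1[C@]2(COC(=O)[C@]1(O)CC=C)C(=O)C[C@@H]1OC[C@H]2C1(C)C | intermediate
24 | methyl 2-(bromomethyl)prop-2-enoate | C=C(CBr)C(=O)OC | starting material
25 | sodium ethanesulfinate | CCS(=O)[O-].[Na+] | starting material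
26 | methyl 2-[(ethylsulfonyl)methyl]prop-2-enoate | C=C(CS(=O)(=O)CC)C(=O)OC | intermediate
27 | 2-[(ethylsulfonyl)methyl]prop-2-en-1-ol | C=C(CO)CS(=O)(=O)CC | intermediate
28 | 2-[(ethylsulfonyl)methyl]prop-2-enal | C=C(C=O)CS(=O)(=O)CC | intermediate
29 | (2Z)-2-[(ethylsulfonyl)methyl]-4-[5′-hydroxy-4′-(2-iodoethyl)-8,8-dimethyl-3,6′-dioxospiro[6-oxabicyclo[3.2.1]octane-2,3′-oxan]-5′-yl]but-2-enal, stereocentres as in 30 (ring A seco iodide) | ICC[C@H]2[C@]3(COC(=O)[C@]2(O)C/C=C(/C=O)CS(=O)(=O)CC)C(=O)C[C@@H]1OC[C@H]3C1(C)C | intermediate
30 | CNP0525385.1, configuration 5R, 8S, 9R, 14S, 20S, 23S in the numbering used here | C=C(C=O)[C@@H]1CC[C@H]2[C@]3(COC(=O)[C@]2(O)C1)C(=O)C[C@@H]1OC[C@H]3C1(C)C | target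

## Step count and least certain steps

Total step count: 20. Longest linear sequence: 15 steps (steps 1–5, 8–15, 19, 20).

**Step 20 (key step).**
- What may go wrong: hydrogen transfer from the allylic C16–H to the C6 radical may compete with the 6-exo closure. Iodine transfer to the ethyl radical is close to thermoneutral. Late in the reaction, chain radicals may add to the new, unhindered acrolein faster than they abstract iodine, so material is lost at high conversion.
- Fallback: it sets out from 23. Cross-metathesis with acrolein (same catalyst) would give (2E)-4-[5′-hydroxy-4′-(2-iodoethyl)-8,8-dimethyl-3,6′-dioxospiro[6-oxabicyclo[3.2.1]octane-2,3′-oxan]-5′-yl]but-2-enal F6. Slow addition of Bu3SnH with AIBN in benzene at 80 °C would close ring A by a Giese cyclisation through the same chair to the saturated aldehyde, the C1-nor target F7. α-Methylenation with Eschenmoser's salt and Et3N then returns to the route at 30, so the acrolein is never exposed to the radical chain.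

**Step 10 (Claisen rearrangement).**
- What may go wrong: E/Z isomerisation of the push–pull enol ether at 160 °C, or a boat pathway, would erode the C8 configuration. Ionisation of the activated allyl ether would scramble regiochemistry.
- Fallback: it sets out from 15. Dilute aqueous HCl in THF would hydrolyse the enol ether to (1S,5S)-2-[(Z)-hydroxymethylidene]-8,8-dimethyl-6-oxabicyclo[3.2.1]octan-3-one F3. Separately, 11 with Boc2O and DMAP would give its tert-butyl carbonate F4. Lewis-base-catalysed allylic alkylation of F3 with F4 ((DHQD)2PHAL or its pseudo-enantiomer, toluene, rt) attaches C8 to C9 on the same bridge face under catalyst control of C8, and returns to the route at 16.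

**Step 2 (rhodium-catalysed 1,4-addition).**
- What may go wrong: slow insertion at the β-carbon next to the quaternary centre, a second addition to the remaining enone, or weak face discrimination on the cross-conjugated dienone.
- Fallback: it sets out from 1 and leaves out step 1. The same catalyst adds 3 to the plain enone to give (3S)-4,4-dimethyl-3-[(E)-2-phenylethenyl]cyclohexan-1-one F1. Kinetic enolisation away from the substituent (LiN(i-Pr)2, Me3SiCl, THF, −78 °C) gives trimethyl({(5S)-4,4-dimethyl-5-[(E)-2-phenylethenyl]cyclohex-1-en-1-yl}oxy)silane F2. Saegusa–Ito oxidation with Pd(OAc)2 in MeCN then returns to the route at 4.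

**Step 13 (Barbier allylation).**
- What may go wrong: enolisation of the keto lactone toward C8 with epimerisation, hydrate formation that slows the addition, or weaker facial control than argued.
- Fallback: it sets out from 19 and returns at 21. The organoindium addition is replaced by a thermal allylboration with allylboronic acid pinacol ester in anhydrous toluene. This is a closed, six-membered transition state without metal salt, water or base. It passes through no new isolated compound (F0).

**Step 19 (cross-metathesis).**
- What may go wrong: slow turnover with the electron-poor 1,1-disubstituted partner, homodimerisation of 23, or decomposition of 28 on the catalyst.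
- Fallback: it sets out from 23. Cross-metathesis with the allylic alcohol 27, a more willing partner, would give 5′-hydroxy-5′-[(2Z)-4-(ethylsulfonyl)-3-(hydroxymethyl)but-2-en-1-yl]-4′-(2-iodoethyl)-8,8-dimethylspiro[6-oxabicyclo[3.2.1]octane-2,3′-oxane]-3,6′-dione F5. MnO2 oxidation of its allylic alcohol returns to the route at 29.

## Further compounds

F1 | step 2 | (3S)-4,4-dimethyl-3-[(E)-2-phenylethenyl]cyclohexan-1-one | O=C1C[C@@H](/C=C/c2ccccc2)C(C)(C)CC1
F2 | step 2 | trimethyl({(5S)-4,4-dimethyl-5-[(E)-2-phenylethenyl]cyclohex-1-en-1-yl}oxy)silane | C[Si](C)(C)OC1=CCC(C)(C)[C@H](/C=C/c2ccccc2)C1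
F3 | step 10 | (1S,5S)-2-[(Z)-hydroxymethylidene]-8,8-dimethyl-6-oxabicyclo[3.2.1]octan-3-one | O=C1C[C@@H]2OC[C@@H](C2(C)C)/C1=C/O
F4 | step 10 | methyl 3-[(tert-butoxycarbonyl)oxy]-2-methylidene-5-[(triisopropylsilyl)oxy]pentanoate (racemic) | C=C(C(=O)OC)C(OC(=O)OC(C)(C)C)CCO[Si](C(C)C)(C(C)C)C(C)C
F0 | step 13 | none | none
F5 | step 19 | 5′-hydroxy-5′-[(2Z)-4-(ethylsulfonyl)-3-(hydroxymethyl)but-2-en-1-yl]-4′-(2-iodoethyl)-8,8-dimethylspiro[6-oxabicyclo[3.2.1]octane-2,3′-oxane]-3,6′-dione, stereocentres as in 30 | ICC[C@H]2[C@]3(COC(=O)[C@]2(O)C/C=C(/CO)CS(=O)(=O)CC)C(=O)C[C@@H]1OC[C@H]3C1(C)C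
F6 | step 20 | (2E)-4-[5′-hydroxy-4′-(2-iodoethyl)-8,8-dimethyl-3,6′-dioxospiro[6-oxabicyclo[3.2.1]octane-2,3′-oxan]-5′-yl]but-2-enal, stereocentres as in 30 | ICC[C@H]2[C@]3(COC(=O)[C@]2(O)C/C=C/C=O)C(=O)C[C@@H]1OC[C@H]3C1(C)C
F7 | step 20 | C1-nor target: ring A closed with a 2-oxoethyl group on C5, stereocentres as in 30 | O=CC[C@@H]1CC[C@H]2[C@]3(COC(=O)[C@]2(O)C1)C(=O)C[C@@H]1OC[C@H]3C1(C)C
A1 | alternative 1 | 2-{[tert-butyl(dimethyl)silyl]oxymethyl}-4,4-dimethyl-5-[(phenylselanyl)methoxy]cyclohex-2-en-1-one, C20 as in 30 | O=C1C[C@H](OC[Se]c2ccccc2)C(C)(C)C=C1CO[Si](C)(C)C(C)(C)C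
A2 | alternative 1 | 2-{[tert-butyl(dimethyl)silyl]oxymethyl}-8,8-dimethyl-6-oxabicyclo[3.2.1]octan-3-one, C9, C20, C23 as in 30 | O=C1C[C@@H]2OC[C@H]([C@H]1CO[Si](C)(C)C(C)(C)C)C2(C)C
A3 | alternative 2 | ring D seco alcohol: C14 triethylsilyl ether with free C20 hydroxyl and C22 methyl, stereocentres as in 30 | C=C(C=O)[C@@H]1CC[C@H]2[C@]3(COC(=O)[C@]2(O[Si](CC)(CC)CC)C1)C(=O)C[C@H](O)C(C)(C)[C@@H]3C
A4 | alternative 2 | C14 triethylsilyl ether of the target | C=C(C=O)[C@@H]1CC[C@H]2[C@]3(COC(=O)[C@]2(O[Si](CC)(CC)CC)C1)C(=O)C[C@@H]1OC[C@H]3C1(C)C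
A5 | alternative 3 | ring C seco methyl ketone with C20 lactol acetate (both anomers) and isopropenyl on C5, other stereocentres as in 30 | C=C(C)[C@@H]1CC[C@H]2[C@](COC(=O)[C@]2(O)C1)(C(C)=O)[C@H]1COC(OC(C)=O)C1(C)C
A6 | alternative 3 | deoxy target carrying isopropenyl in place of the acrolein | C=C(C)[C@@H]1CC[C@H]2[C@]3(COC(=O)[C@]2(O)C1)C(=O)C[C@@H]1OC[C@H]3C1(C)C
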